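Follow the L rather than the E: the first thing to settle for this flask is how many L each lost Z takes up.

| setting | teal | red | amber | flask |
|---|---|---|---|---|
| Z | 21 mM | 21 mM | 42 mM | 21 mM |
| L | 12 mM | 17 mM | 23.1 mM | 23.1 mM |
| remark | run made earlier | run made earlier | run made earlier |  |
| time |  |  |  | 15 h |

| run | time / h | E / % | Z / % |
|---|---|---|---|
| teal | 0.333 | 1.8 | 73.7 |
| teal | 1.00 | 5.4 | 56.9 |
| teal | 4.00 | 2.2 | 52.0 |
| teal | 15.0 | 0 | 52.4 |
| red | 0.333 | 5.3 | 64.1 |
| red | 1.00 | 10.5 | 44.6 |
| red | 4.00 | 3.9 | 37.2 |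
| red | 15.0 | 2.0 | 37.9 |
| amber | 0.333 | 5.0 | 64.6 |
| amber | 1.00 | 5.3 | 54.2 |
| amber | 4.00 | 1.7 | 53.5 |
| amber | 15.0 | 0 | 53.9 |

(standard deviation of a reading: 0.5 percentage points)

- on the list of suspects stand: Z + L -> D + J; L + D -> E + J; L + E -> G + J; E <-> Q

- when, up to 15 h, the flask holds most E
- the amount of E, in percent of the Z charged, at that time
- the first time at which E reaches 12 %, in the same percent

The suspects are Z + L → D + J, L + D → E + J, L + E → G + J and E ⇌ Q.

In the first instants of a run no D is charged, so Z + L is the open step and each Z lost costs one L. Then D builds up and competes for L. In red, E reads 5.3 % at 0.333 h and 10.5 % at 1.00 h. Later red's E falls from 3.9 % at 4.00 h to 2.0 % at 15.0 h, while Z reads 37.2 % and then 37.9 %. So E looks like a passage, with Q as its likely outlet.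

The flat Z is taken here as the point where the charged L is bound. Teal then gives 1.20 for L spent per Z lost, n, at a charge ratio L/Z of 0.571. Amber, at twice the Z and a ratio of 0.550, reads 1.19, close to teal. So n looks tied to the ratio. Red, at 0.810, reads 1.30.

My own reckoning runs a straight line through teal and red to the flask's ratio of 1.10, which gives n = 1.43. The flask should then end with Z at 23.1 %. With G taken as small, E, G and Q together should hold 33.0 % of the Z charged. This reckoning gives no peak.

The forecast puts the peak of E at 15 % at 1.1 h, and the asked level at 0.55 h. On the later fall of E it says: “That points to E → Q, which is largely one-way”.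

The flask gives 17.2 % at 1.25 h and the asked level at 0.528 h, each within the forecast's margin.

    Z + L → D + J (k = 0.0310 M⁻¹ s⁻¹)
    L + D → E + J (k = 0.0190 M⁻¹ s⁻¹)
    L + E → G + J (k = 4.90 × 10⁻⁴ M⁻¹ s⁻¹)
    E ⇌ Q (K = 20.0, k = 1.50 × 10⁻⁴ s⁻¹)

At 15.0 h the flask holds Z 22.4 %, L 0 %, the limiting reagent, and J 23.1 mM, so n stands at 1.42 and E, G and Q together at 32.2 %. The half-life of E by its forward step to Q, 1.3 h, is shorter than 15 h, and the flask ends with Q 30.4 % beside E 1.53 %. A neighbour flask with Z at 8.4 mM and its other charges as in this flask peaks at 38.2 % of E, ends with Z 0 % and Q 91.8 %, and has n = 2.03.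

(Readings and results come from a simulation on assumed constants; noise was put on by code.)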